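The readings are simulated for an exercise.

The north-east and south runs differ in charged [X], and two people disagree about what that difference means for a repeat at a charge between them.

| flask | X | remark | time |
|---|---|---|---|
| north-east | 0.25 mM | run made earlier |  |
| south | 1 mM | run made earlier |  |
| flask | 0.50 mM |  | 5.0 min |

- north-east (time / min: D / %, Q / %): 0.417: 15.4, 2.3; 0.833: 25.2, 7.5; 1.50: 30.3, 19.0; 3.00: 25.2, 40.3; 6.00: 9.2, 55.8
- south (time / min: D / %, Q / %): 0.417: 15.1, 2.7; 0.833: 22.8, 7.3; 1.50: 27.1, 18.2; 3.00: 22.4, 37.6; 6.00: 8.4, 50.3

(each reading ± 0.5 percentage points)

1. time, not beyond 5.0 min, at which the flask holds most D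
2. the amount of D, in percent of the X charged, at that time



The first holds the flat view: X goes to D and D goes to Q, each by first order, so percentages ignore the charge and the flask should repeat the north-east reading of 30.3% at 1.50 min. She points to the earliest D readings, 15.4% and 15.1%, which lie closer together than one standard deviation.

The second points to 1.50 min, the highest D reading in both runs, where the south run reads 27.1%. That gap of 3.2 percentage points exceeds the scatter, so he holds that charge costs D. The flask lies a third of the way from north-east to south, which gives a first answer of 29.2%.

But a dent should take a share of the D present, not fixed points, so we go round once more. The dent rate, the logarithmic loss of D per mM of X charged, read here from these two scattered readings, is 0.149 mM⁻¹. Scaled from the north-east reading at 1.50 min, it gives 29.2% for the flask, and that is my reckoning of its highest D, with the peak to be sought near that time.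

The forecast sides with the dent, “if loss scales with concentration”, and says 29.6% at 1.8 min.

The flask gives 29.4% at 1.68 min.

    D → Q (k = 0.0110 s⁻¹)
    X + D → Z (k = 3.40 L mol⁻¹ s⁻¹)
    X → D (k = 0.00810 s⁻¹)
    Q ⇌ J (K = 0.960, k = 0.00290 s⁻¹)

That lies 0.20 points from my reckoning. With only the charge of X changed from the north-east run, the highest D goes from 30.3% to 29.4%, while the flat view keeps the earliest readings at 0.417 min. X + D → Z is a second-order side reaction. In the neighbouring flask charged with 2.0 mM of X, the dent rate carried on from this flask gives 23.5%. That flask reaches a highest D of 25.0%, more than reckoned, and at 5.00 min it holds Z at 24.7%, each Z counted as two, against 7.83% in this flask.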